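**Strategy.** The route rests on disconnecting the bond between geranyl C1'' (the benzylic CH2) and C8. C8 is the ring A carbon flanked by the two oxygen-bearing carbons C7 and C8a, that is, C2 of a resorcinol. On symmetric 1,3-bis(methoxymethoxy)benzene both MOM ethers direct lithiation to that single carbon. CuI-catalysed SN2 coupling with geranyl bromide then installs the intact E-geranyl chain in one operation, with no C6 or O-alkylated isomers. Because the product is still symmetric, one further ortho-lithiation/acetylation gives the correct 1,2,3,4-pattern. Ring C follows by chromone formation, and C2 is set by asymmetric 1,4-addition of an arylboronic acid catalysed by [Rh(OH)(cod)]2 and a chiral bisphosphine.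

Key step: step 2

Remark on the chemistry: the sense of induction in step 6 is assigned by analogy with arylboronic acid addition to cyclohexenone under (S)-configured biaryl bisphosphine control (aryl to the Re face of chromone C2, giving 2S); if a test run shows the opposite sense, the (R)-ligand is used.

**Step 1**
Reactants: 1 resorcinol
Product: 2 1,3-bis(methoxymethoxy)benzene
Conditions: MOMCl (2.5 equiv), i-Pr2NEt (3 equiv), CH2Cl2, 0 °C → rt
Reagents that add atoms: chloromethyl methyl ether (MOMCl), COCCl
Why: Williamson-type O-alkylation of both phenols by the reactive α-chloro ether under amine base should give the bis-acetal, which is the directing-group pattern needed for step 2; no stereocenter is formed.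

**Step 2**
Reactants: 2 1,3-bis(methoxymethoxy)benzene; 3 geranyl bromide [(2E)-1-bromo-3,7-dimethylocta-2,6-diene]
Product: 5 2-[(2E)-3,7-dimethylocta-2,6-dien-1-yl]-1,3-bis(methoxymethoxy)benzene, via 2-lithio arene 4 (not isolated)
Conditions: n-BuLi (1.1 equiv), THF, 0 °C → rt; then CuI (10 mol %), 3 (1.0 equiv), −78 °C → rt
Reagents that add atoms: none
Why: Directed ortho-metalation: n-BuLi is pre-coordinated by both MOM ethers and removes the one proton between them (C2 of the resorcinol, the future C8), the only doubly activated ring position, to give aryllithium 4. Transmetalation to a catalytic arylcopper/cuprate species is followed by oxidative addition to the allylic C–Br bond and reductive elimination at the unsubstituted terminus, i.e. a CuI-catalysed SN2 allylic substitution by an aryl nucleophile; the closest known reaction type is the geranylation of lithiated resorcinol diethers used for cannabigerol-type arenes. No ring is closed and no stereocenter is created. Three selectivities are needed: ring regiochemistry (secured by the two flanking MOM groups of the symmetric substrate), alpha over gamma attack (secured by the gamma,gamma-disubstituted terminus, which disfavours a quaternary benzylic carbon) and retention of the 2E geometry (the geranyl unit reacts as the electrophile at low temperature and passes through no free allyl cation or anion). C-alkylation is exclusive because both oxygens are masked.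

**Step 3**
Reactants: 5 2-[(2E)-3,7-dimethylocta-2,6-dien-1-yl]-1,3-bis(methoxymethoxy)benzene
Product: 8 1-{3-[(2E)-3,7-dimethylocta-2,6-dien-1-yl]-2,4-bis(methoxymethoxy)phenyl}ethan-1-one, via 4-lithio arene 6 (not isolated), via lithium hemiaminal adduct 7 (not isolated)
Conditions: n-BuLi, TMEDA, THF, −20 → 0 °C; then MeC(O)N(OMe)Me, −78 → 0 °C; H2O quench
Reagents that add atoms: N-methoxy-N-methylacetamide, CC(=O)N(C)OC
Why: Directed ortho-metalation next to a MOM ether (the two remaining ortho sites are equivalent by symmetry) followed by Weinreb ketone synthesis, in which the chelated tetrahedral adduct 7 releases the methyl ketone only on aqueous quench so that over-addition is avoided; no stereocenter is formed.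

**Step 4**
Reactants: 8 1-{3-[(2E)-3,7-dimethylocta-2,6-dien-1-yl]-2,4-bis(methoxymethoxy)phenyl}ethan-1-one
Product: 9 1-{3-[(2E)-3,7-dimethylocta-2,6-dien-1-yl]-2-hydroxy-4-(methoxymethoxy)phenyl}ethan-1-one
Conditions: HCl (0.5 M in MeOH), CH2Cl2, 0 °C → rt, stopped when 8 is consumed
Reagents that add atoms: none
Why: Acid-catalysed acetal solvolysis (transacetalisation to methanol) should be clearly faster for the MOM ether ortho to the acetyl group, which is twisted by its two neighbours and leaves as a carbonyl-chelated phenol, so the 4-OMOM group and the alkenes should survive brief dilute acid.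

**Step 5**
Reactants: 9 1-{3-[(2E)-3,7-dimethylocta-2,6-dien-1-yl]-2-hydroxy-4-(methoxymethoxy)phenyl}ethan-1-one
Product: 11 8-[(2E)-3,7-dimethylocta-2,6-dien-1-yl]-7-(methoxymethoxy)-4H-chromen-4-one, via enaminone 10 (not isolated)
Conditions: DMF-DMA, toluene, 90 °C; concentrate; then aq. HCl (1 M), CH2Cl2, rt
Reagents that add atoms: N,N-dimethylformamide dimethyl acetal (DMF-DMA), COC(OC)N(C)C
Why: Condensation of the methyl ketone with DMF-DMA to the enaminone, then acid-promoted 6-endo addition–elimination of the ortho phenol with loss of dimethylamine, is the standard enaminone route to 2,3-unsubstituted chromones and is mild enough for the aryl MOM ether and the trisubstituted alkenes.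

**Step 6**
Reactants: 11 8-[(2E)-3,7-dimethylocta-2,6-dien-1-yl]-7-(methoxymethoxy)-4H-chromen-4-one; 12 [4-(methoxymethoxy)phenyl]boronic acid
Product: 13 (2S)-8-[(2E)-3,7-dimethylocta-2,6-dien-1-yl]-7-(methoxymethoxy)-2-[4-(methoxymethoxy)phenyl]-2,3-dihydro-4H-chromen-4-one
Conditions: 12 (3 equiv), [Rh(OH)(cod)]2 (2.5 mol %), (S)-MeO-F12-BIPHEP [(S)-6,6'-dimethoxy-2,2'-bis{bis(3,4,5-trifluorophenyl)phosphino}biphenyl, 5.5 mol %], CH2Cl2/H2O, rt
Reagents that add atoms: none
Why: Hayashi–Miyaura asymmetric 1,4-addition of an arylboronic acid to a chromone, in which the aryl–rhodium species carrying the electron-poor (S)-bisphosphine inserts the C2=C3 bond with aryl delivery to the Re face of C2 (ligand control) to set the 2S center, while the base-free medium avoids ring opening of the flavanone and the unactivated trisubstituted alkenes do not insert.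

**Step 7**
Reactants: 13 (2S)-8-[(2E)-3,7-dimethylocta-2,6-dien-1-yl]-7-(methoxymethoxy)-2-[4-(methoxymethoxy)phenyl]-2,3-dihydro-4H-chromen-4-one
Product: 14 (2S)-7,4'-dihydroxy-8-geranylflavanone
Conditions: HCl (3 M aq.)/MeOH, 45 °C, stopped at full conversion
Reagents that add atoms: none
Why: Acid-catalysed solvolysis of the two aryl MOM acetals (transacetalisation to methanol) should free both phenols, the C2 center not being epimerisable by enolisation and the moderate temperature limiting addition of the 7-OH to the geranyl alkene.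

**Compound list**
1 | resorcinol (benzene-1,3-diol) | Oc1cccc(O)c1 | starting material
2 | 1,3-bis(methoxymethoxy)benzene | COCOc1cccc(OCOC)c1 | intermediate
3 | geranyl bromide, (2E)-1-bromo-3,7-dimethylocta-2,6-diene | CC(C)=CCC/C(C)=C/CBr | starting material
4 | [2,6-bis(methoxymethoxy)phenyl]lithium (2-lithio arene) | COCOc1cccc(OCOC)c1[Li] | intermediate
5 | 2-[(2E)-3,7-dimethylocta-2,6-dien-1-yl]-1,3-bis(methoxymethoxy)benzene | CC(C)=CCC/C(C)=C/Cc1c(OCOC)cccc1OCOC | intermediate
6 | {3-[(2E)-3,7-dimethylocta-2,6-dien-1-yl]-2,4-bis(methoxymethoxy)phenyl}lithium (4-lithio arene) | CC(C)=CCC/C(C)=C/Cc1c(OCOC)ccc([Li])c1OCOC | intermediate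
7 | lithium 1-{3-[(2E)-3,7-dimethylocta-2,6-dien-1-yl]-2,4-bis(methoxymethoxy)phenyl}-1-[methoxy(methyl)amino]ethan-1-olate (lithium hemiaminal adduct, configuration at the new carbon undefined) | CC(C)=CCC/C(C)=C/Cc1c(OCOC)ccc(C(C)(O[Li])N(C)OC)c1OCOC | intermediate
8 | 1-{3-[(2E)-3,7-dimethylocta-2,6-dien-1-yl]-2,4-bis(methoxymethoxy)phenyl}ethan-1-one | CC(C)=CCC/C(C)=C/Cc1c(OCOC)ccc(C(C)=O)c1OCOC | intermediate
9 | 1-{3-[(2E)-3,7-dimethylocta-2,6-dien-1-yl]-2-hydroxy-4-(methoxymethoxy)phenyl}ethan-1-one | CC(C)=CCC/C(C)=C/Cc1c(OCOC)ccc(C(C)=O)c1O | intermediate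
10 | (2E)-3-(dimethylamino)-1-{3-[(2E)-3,7-dimethylocta-2,6-dien-1-yl]-2-hydroxy-4-(methoxymethoxy)phenyl}prop-2-en-1-one (enaminone) | CC(C)=CCC/C(C)=C/Cc1c(OCOC)ccc(C(=O)/C=C/N(C)C)c1O | intermediate
11 | 8-[(2E)-3,7-dimethylocta-2,6-dien-1-yl]-7-(methoxymethoxy)-4H-chromen-4-one | CC(C)=CCC/C(C)=C/Cc1c(OCOC)ccc2c1OC=CC2=O | intermediate
12 | [4-(methoxymethoxy)phenyl]boronic acid | COCOc1ccc(B(O)O)cc1 | starting material
13 | (2S)-8-[(2E)-3,7-dimethylocta-2,6-dien-1-yl]-7-(methoxymethoxy)-2-[4-(methoxymethoxy)phenyl]-2,3-dihydro-4H-chromen-4-one | CC(C)=CCC/C(C)=C/Cc1c(OCOC)ccc2c1O[C@H](c1ccc(OCOC)cc1)CC2=O | intermediate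
14 | (2S)-7,4'-dihydroxy-8-geranylflavanone, (2S)-8-[(2E)-3,7-dimethylocta-2,6-dien-1-yl]-7-hydroxy-2-(4-hydroxyphenyl)-2,3-dihydro-4H-chromen-4-one | CC(C)=CCC/C(C)=C/Cc1c(O)ccc2c1O[C@H](c1ccc(O)cc1)CC2=O | target

**Step count.** Total: 7 steps. Longest linear sequence: 7 steps (1 → 14).

**Steps most likely to fail**

Step 6. The 7-alkoxy group makes chromone 11 an electron-rich, sluggish acceptor, so protodeboronation of 12 may outrun insertion, and facial selectivity may be insufficient. The fallback sets out from 9 and comes back at 13. Claisen–Schmidt condensation of 9 with commercial 4-(methoxymethoxy)benzaldehyde (KOH, EtOH, rt) should give (2E)-1-{3-[(2E)-3,7-dimethylocta-2,6-dien-1-yl]-2-hydroxy-4-(methoxymethoxy)phenyl}-3-[4-(methoxymethoxy)phenyl]prop-2-en-1-one F4. Oxa-Michael cyclisation (NaOAc, EtOH, reflux) should give the racemic 8-geranyl-7-(methoxymethoxy)-2-[4-(methoxymethoxy)phenyl]chroman-4-one F5. Kinetic resolution by Noyori asymmetric transfer hydrogenation with RuCl(p-cymene)[(R,R)-TsDPEN] in HCO2H/Et3N/EtOAc, run slightly past half conversion, should reduce the 2R ketone to the (2R,4R)-cis-flavan-4-ol bis-MOM ether F6. This would leave (2S)-13, which is separated by chromatography; the trisubstituted alkenes are inert to this catalyst.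

Step 3. The aryllithium may not form cleanly because the doubly activated benzylic/allylic CH2 of the geranyl group can be deprotonated instead of, or by equilibration from, the ring position. The fallback sets out from 2 and comes back at 6. Bromination of 2 (NBS, MeCN, 0 °C) should give 1-bromo-2,4-bis(methoxymethoxy)benzene F1. LiTMP in THF at −78 °C should remove the proton between the two MOM ethers to give [3-bromo-2,6-bis(methoxymethoxy)phenyl]lithium F2. This is geranylated with 3 under CuI catalysis exactly as in step 2 to give 1-bromo-3-[(2E)-3,7-dimethylocta-2,6-dien-1-yl]-2,4-bis(methoxymethoxy)benzene F3. Bromine–lithium exchange on F3 (n-BuLi, THF, −78 °C) is far faster than any deprotonation and generates 6 regiospecifically, which is trapped at once with N-methoxy-N-methylacetamide as in step 3.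

Step 7. Under Brønsted acid the liberated 7-OH (or MeOH/HCl) may add across the C2''=C3'' alkene to give chroman-type products, and the C2 configuration may erode slowly through acid-mediated opening of ring C. The fallback sets out from 13 and comes back at 14. Silyl transfer with TMSOTf/2,2'-bipyridyl (CH2Cl2, 0 °C → rt) should convert both aryl MOM ethers, via an N-(methoxymethyl)bipyridinium salt, into the bis(trimethylsilyl) ether of the target F7. Neutral aqueous hydrolysis should then give 14 without exposure to protic acid.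

**Further compounds**
F1 | step 3 | 1-bromo-2,4-bis(methoxymethoxy)benzene | COCOc1ccc(Br)c(OCOC)c1
F2 | step 3 | [3-bromo-2,6-bis(methoxymethoxy)phenyl]lithium | COCOc1ccc(Br)c(OCOC)c1[Li]
F3 | step 3 | 1-bromo-3-[(2E)-3,7-dimethylocta-2,6-dien-1-yl]-2,4-bis(methoxymethoxy)benzene | CC(C)=CCC/C(C)=C/Cc1c(OCOC)ccc(Br)c1OCOC
F4 | step 6 | (2E)-1-{3-[(2E)-3,7-dimethylocta-2,6-dien-1-yl]-2-hydroxy-4-(methoxymethoxy)phenyl}-3-[4-(methoxymethoxy)phenyl]prop-2-en-1-one | CC(C)=CCC/C(C)=C/Cc1c(OCOC)ccc(C(=O)/C=C/c2ccc(OCOC)cc2)c1O
F5 | step 6 | racemic 8-[(2E)-3,7-dimethylocta-2,6-dien-1-yl]-7-(methoxymethoxy)-2-[4-(methoxymethoxy)phenyl]-2,3-dihydro-4H-chromen-4-one | CC(C)=CCC/C(C)=C/Cc1c(OCOC)ccc2c1OC(c1ccc(OCOC)cc1)CC2=O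
F6 | step 6 | (2R,4R)-8-[(2E)-3,7-dimethylocta-2,6-dien-1-yl]-7-(methoxymethoxy)-2-[4-(methoxymethoxy)phenyl]chroman-4-ol | CC(C)=CCC/C(C)=C/Cc1c(OCOC)ccc2c1O[C@@H](c1ccc(OCOC)cc1)C[C@H]2O
F7 | step 7 | (2S)-8-[(2E)-3,7-dimethylocta-2,6-dien-1-yl]-7-(trimethylsilyloxy)-2-[4-(trimethylsilyloxy)phenyl]-2,3-dihydro-4H-chromen-4-one | CC(C)=CCC/C(C)=C/Cc1c(O[Si](C)(C)C)ccc2c1O[C@H](c1ccc(O[Si](C)(C)C)cc1)CC2=O
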